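The route rests on cutting ring C (the pyranone) of fragment 2, the 8-chloro-5,7-dihydroxyisoflavone unit, at O1–C2 and C3–C4. O1, C8a, C4a and C4 come from a chlorinated salicylaldehyde, C2 and C3 from an aryl(trimethylsilyl)alkyne that already carries the complete fragment 1 (the 8-aryloxy-7,4'-dimethoxyisoflavone) on its aryl group. A rhodium-catalysed oxidative annulation forms both bonds and closes ring C in one operation, silicon steering the aryl group to C3. All four phenols travel as methyl ethers; protodesilylation and BBr3 demethylation finish the synthesis.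

Key step: step 7

Remark: both isoflavone units are numbered as chromones (O1, C2, C3, C4, C4a, C5 to C8, C8a; primed locants on ring B); fragment 1 is the 7,4'-dioxygenated unit bearing the ether oxygen at C8, fragment 2 the 8-chloro-5,7-dioxygenated unit; the target has no stereocentre.

Step 1
Reactants: 1 3,5-dimethoxyphenol
Product: 2 2-chloro-3,5-dimethoxyphenol
Conditions: SO2Cl2 (1.0 equiv), 2,2,6,6-tetramethylpiperidine (10 mol%), toluene, −10 °C to rt
Reagents that add atoms: sulfuryl chloride, O=S(=O)(Cl)Cl
Why: Amine-catalysed ortho-selective electrophilic aromatic chlorination, in which the N-chloroamine formed from SO2Cl2 is held by the phenol O–H and delivers chlorine to one of the two equivalent ortho positions (C2/C6) in preference to the para position C4, one equivalent of reagent limiting the reaction to the monochloride.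

Step 2
Reactants: 2 2-chloro-3,5-dimethoxyphenol
Product: 4 3-chloro-2-hydroxy-4,6-dimethoxybenzaldehyde, via salicyl alcohol 3 (not isolated)
Conditions: MgCl2, Et3N, (CH2O)n, MeCN, reflux; aq. HCl work-up
Reagents that add atoms: paraformaldehyde (as formaldehyde), C=O
Why: Casnati–Skattebøl magnesium-mediated ortho-formylation, in which the magnesium phenoxide binds formaldehyde and forms the C–C bond at C6, the only free position ortho to the phenol oxygen, and the magnesium alkoxide of 3 is then oxidised to the aldehyde by hydride transfer to a second formaldehyde.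

Step 3
Reactants: 5 pyrogallol; 6 4-methoxyphenylacetic acid
Product: 8 7,8-dihydroxy-4'-methoxyisoflavone, via deoxybenzoin 7 (not isolated)
Conditions: BF3·OEt2, 85 °C; then DMF, MsCl, 70 °C; aq. NaOAc work-up
Reagents that add atoms: N,N-dimethylformamide, CN(C)C=O
Why: BF3-promoted Friedel–Crafts C-acylation of pyrogallol at C4 (ortho and para to hydroxyl groups) followed in the same pot by C-formylation of the methylene group of the boron-chelated deoxybenzoin with the iminium reagent from DMF and MsCl and cyclodehydration onto the ortho hydroxyl, which is the one-pot deoxybenzoin route to isoflavones.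

Step 4
Reactants: 8 7,8-dihydroxy-4'-methoxyisoflavone
Product: 9 8-hydroxy-7,4'-dimethoxyisoflavone
Conditions: MeI (1.1 equiv), NaHCO3, DMF, 40 °C
Reagents that add atoms: iodomethane, CI
Why: Williamson ether synthesis under acidity control, since the 7-hydroxyl is para to the pyranone carbonyl (a vinylogous acid) and is the only phenol that hydrogencarbonate ionises, so the less acidic 8-hydroxyl should stay free for step 5.

Step 5
Reactants: 9 8-hydroxy-7,4'-dimethoxyisoflavone; 10 1-bromo-4-iodobenzene
Product: 11 8-(4-bromophenoxy)-7,4'-dimethoxyisoflavone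
Conditions: 10 (1.5 equiv), CuI (10 mol%), picolinic acid (20 mol%), K3PO4, DMSO, 90 °C
Reagents that add atoms: none
Why: Ullmann-type copper-catalysed diaryl ether coupling with a picolinic acid ligand system suited to ortho-disubstituted phenols, in which monovalent copper takes the C–I bond of 10 far faster than the C–Br bond, so that the bromide is kept for step 6.

Step 6
Reactants: 11 8-(4-bromophenoxy)-7,4'-dimethoxyisoflavone; 12 ethynyltrimethylsilane
Product: 13 7,4'-dimethoxy-8-[4-(trimethylsilylethynyl)phenoxy]isoflavone
Conditions: 12 (2 equiv), Pd(PPh3)2Cl2 (5 mol%), CuI (5 mol%), Et3N, DMF, 70 °C, sealed tube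
Reagents that add atoms: none
Why: Sonogashira coupling of the aryl bromide with the terminal C–H of the silylacetylene under amine conditions that leave the pyranone ring, the diaryl ether and the C–Si bond untouched and install the silylalkyne without any strong base.

Step 7
Reactants: 4 3-chloro-2-hydroxy-4,6-dimethoxybenzaldehyde; 13 7,4'-dimethoxy-8-[4-(trimethylsilylethynyl)phenoxy]isoflavone
Product: 14 2-trimethylsilyl derivative of the tetra-O-methyl target
Conditions: 4 (1.3 equiv), [Cp*RhCl2]2 (pentamethylcyclopentadienyl rhodium dichloride dimer, 2.5 mol%), Cu(OAc)2 (2.2 equiv), o-xylene, 120 °C, N2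
Reagents that add atoms: none
Why: The phenoxide of 4 binds the trivalent rhodium acetate species formed from [Cp*RhCl2]2 and Cu(OAc)2, acetate-assisted cleavage of the formyl C–H bond gives a five-membered acylrhodacycle, alkyne 13 inserts into the rhodium–acyl bond (forming C3–C4), and C–O reductive elimination from the seven-membered rhodacycle forms O1–C2, after which Cu(OAc)2 returns monovalent rhodium to the trivalent state. The closest known reaction type is the rhodium-catalysed oxidative annulation of salicylaldehydes with internal alkynes to 2,3-disubstituted chromones through aldehyde C–H activation. Ring C of fragment 2 is closed as a formal [4+2] annulation whose last bond, O1–C2, arises by reductive elimination at the metal, and no stereocentre is formed. The selectivity that matters is the sense of insertion: the silicon-bearing alkyne carbon is expected to end on rhodium, the preference that silylalkynes show in Larock-type annulations owing to the long C–Si bond and α-silyl stabilisation of the carbon–metal bond, which places the aryl group on C3 and silicon on C2. This regiochemical outcome is the one point of the route that rests on analogy. Hydroxyl-assisted formyl activation of 4 should be much faster than ketone-directed C5–H activation of the fragment 1 chromone in 13, and any loss of silicon in the pot would only give 15 one step early.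

Step 8
Reactants: 14 2-trimethylsilyl derivative of the tetra-O-methyl target
Product: 15 tetra-O-methyl ether of the target
Conditions: TBAF, AcOH, THF, 0 °C to rt
Reagents that add atoms: none
Why: Fluoride-induced protodesilylation, in which fluoride forms a pentacoordinate silicate, the C2–Si bond breaks to an oxygen-stabilised vinyl anion equivalent that acetic acid protonates, and the buffer keeps the medium from opening either pyranone ring.

Step 9
Reactants: 15 tetra-O-methyl ether of the target
Product: 16 Bisoflavolin G
Conditions: BBr3 (excess), CH2Cl2, −78 °C to rt; then MeOH, H2O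
Reagents that add atoms: none
Why: Lewis acid cleavage of aryl methyl ethers, in which BBr3 coordinates each methoxy oxygen and bromide attacks the methyl carbon (SN2), a path closed to the diaryl ether, the aryl chloride and the chromone rings, with the C5 methoxy group of fragment 2 expected to go first through chelation to the C4 carbonyl.

Compound list
1 | 3,5-dimethoxyphenol | COc1cc(O)cc(OC)c1 | starting material
2 | 2-chloro-3,5-dimethoxyphenol | COc1cc(O)c(Cl)c(OC)c1 | intermediate
3 | 2-chloro-6-(hydroxymethyl)-3,5-dimethoxyphenol (salicyl alcohol, not isolated) | COc1cc(OC)c(CO)c(O)c1Cl | intermediate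
4 | 3-chloro-2-hydroxy-4,6-dimethoxybenzaldehyde | COc1cc(OC)c(C=O)c(O)c1Cl | intermediate
5 | pyrogallol (benzene-1,2,3-triol) | Oc1cccc(O)c1O | starting material
6 | 4-methoxyphenylacetic acid | COc1ccc(CC(=O)O)cc1 | starting material
7 | 2-(4-methoxyphenyl)-1-(2,3,4-trihydroxyphenyl)ethan-1-one (deoxybenzoin, not isolated) | COc1ccc(CC(=O)c2ccc(O)c(O)c2O)cc1 | intermediate
8 | 7,8-dihydroxy-3-(4-methoxyphenyl)-4H-chromen-4-one (7,8-dihydroxy-4'-methoxyisoflavone) | COc1ccc(-c2coc3c(O)c(O)ccc3c2=O)cc1 | intermediate
9 | 8-hydroxy-7-methoxy-3-(4-methoxyphenyl)-4H-chromen-4-one (8-hydroxy-7,4'-dimethoxyisoflavone) | COc1ccc(-c2coc3c(O)c(OC)ccc3c2=O)cc1 | intermediate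
10 | 1-bromo-4-iodobenzene | Brc1ccc(I)cc1 | starting material
11 | 8-(4-bromophenoxy)-7-methoxy-3-(4-methoxyphenyl)-4H-chromen-4-one | COc1ccc(-c2coc3c(Oc4ccc(Br)cc4)c(OC)ccc3c2=O)cc1 | intermediate
12 | ethynyltrimethylsilane | C#C[Si](C)(C)C | starting material
13 | 7-methoxy-3-(4-methoxyphenyl)-8-{4-[(trimethylsilyl)ethynyl]phenoxy}-4H-chromen-4-one | COc1ccc(-c2coc3c(Oc4ccc(C#C[Si](C)(C)C)cc4)c(OC)ccc3c2=O)cc1 | intermediate
14 | 8-chloro-5,7-dimethoxy-3-(4-{[7-methoxy-3-(4-methoxyphenyl)-4-oxo-4H-chromen-8-yl]oxy}phenyl)-2-(trimethylsilyl)-4H-chromen-4-one | COc1ccc(-c2coc3c(Oc4ccc(-c5c([Si](C)(C)C)oc6c(Cl)c(OC)cc(OC)c6c5=O)cc4)c(OC)ccc3c2=O)cc1 | intermediate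
15 | 8-chloro-5,7-dimethoxy-3-(4-{[7-methoxy-3-(4-methoxyphenyl)-4-oxo-4H-chromen-8-yl]oxy}phenyl)-4H-chromen-4-one | COc1ccc(-c2coc3c(Oc4ccc(-c5coc6c(Cl)c(OC)cc(OC)c6c5=O)cc4)c(OC)ccc3c2=O)cc1 | intermediate
16 | Bisoflavolin G | O=c1c(-c2ccc(O)cc2)coc2c(Oc3ccc(-c4coc5c(Cl)c(O)cc(O)c5c4=O)cc3)c(O)ccc12 | target

Total step count: 9 steps. Longest linear sequence: 7 steps (from 5 to 16 through steps 3 to 9); the aldehyde branch (steps 1 and 2) joins at step 7.

Steps most likely to fail

Step 7. The alkyne may insert in the opposite sense (aryl carbon on rhodium, leading to the 2-aryl-3-silyl chromone). The alkynyl C–Si bond may be cleaved by acetate before insertion, followed by copper-mediated alkyne dimerisation. The acylrhodium may lose CO, or ketone-directed C–H activation of the fragment 1 chromone may compete. The fallback gives up the annulation and forms the C3–aryl bond of fragment 2 by Suzuki–Miyaura coupling of a 3-iodochromone, the established isoflavone construction. It sets out from aldehyde 4 and bromide 11 and returns at 15. Addition of MeMgBr (excess, THF, 0 °C) to 4 should give racemic 1-(3-chloro-2-hydroxy-4,6-dimethoxyphenyl)ethanol F1, which MnO2 (CH2Cl2, rt) oxidises to 1-(3-chloro-2-hydroxy-4,6-dimethoxyphenyl)ethan-1-one F2. Condensation with N,N-dimethylformamide dimethyl acetal (90 °C) gives (E)-1-(3-chloro-2-hydroxy-4,6-dimethoxyphenyl)-3-(dimethylamino)prop-2-en-1-one F3, and iodine (CHCl3, rt) cyclises it with loss of dimethylamine to 8-chloro-3-iodo-5,7-dimethoxy-4H-chromen-4-one F4. Miyaura borylation of 11 (B2pin2, Pd(dppf)Cl2, KOAc, dioxane, 90 °C) gives 7-methoxy-3-(4-methoxyphenyl)-8-[4-(4,4,5,5-tetramethyl-1,3,2-dioxaborolan-2-yl)phenoxy]-4H-chromen-4-one F5. Coupling of F4 with F5 (Pd(dppf)Cl2, Na2CO3, DME/H2O, 80 °C) at the C–I bond, which reacts well before the C8–Cl bond, gives 15, and the route resumes at step 9; steps 6 and 8 are then not needed.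

Step 1. Chlorination at C4 (para to the hydroxyl, between the two methoxy groups) or double chlorination may compete with ortho attack, because the uncatalysed reaction of this very electron-rich phenol with SO2Cl2 is fast. The fallback fixes the position by directed ortho-metalation; it sets out from 1 and returns at 2. Carbamoylation of 1 (ClCONEt2, K2CO3, MeCN, reflux) gives 3,5-dimethoxyphenyl N,N-diethylcarbamate F6. Lithiation (s-BuLi, TMEDA, THF, −78 °C), which the carbamate should direct to C2 between itself and a methoxy group, and quenching with C2Cl6 give 2-chloro-3,5-dimethoxyphenyl N,N-diethylcarbamate F7. Hydrolysis (NaOH, EtOH/H2O, reflux) releases 2.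

Step 5. The C–O coupling of the ortho-disubstituted phenoxide may be slow, so that base-induced opening of the pyranone ring or reduction of the aryl iodide takes over. The fallback replaces the copper coupling by nucleophilic aromatic substitution and builds the alkyne from an aldehyde; it sets out from 9 and returns at 13. Reaction of 9 with 4-fluorobenzaldehyde (K2CO3, DMF, 110 °C) should give 4-{[7-methoxy-3-(4-methoxyphenyl)-4-oxo-4H-chromen-8-yl]oxy}benzaldehyde F8. Ohira–Bestmann homologation (dimethyl (1-diazo-2-oxopropyl)phosphonate, K2CO3, MeOH, rt) gives 8-(4-ethynylphenoxy)-7-methoxy-3-(4-methoxyphenyl)-4H-chromen-4-one F9. C-silylation of the terminal alkyne (TMSOTf, Et3N, catalytic Zn(OTf)2, CH2Cl2, rt) gives 13, and the route resumes at step 7; compounds 10, 11 and 12 are then not needed.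

Further compounds
F1 | step 7 | racemic 1-(3-chloro-2-hydroxy-4,6-dimethoxyphenyl)ethanol | COc1cc(OC)c(C(C)O)c(O)c1Cl
F2 | step 7 | 1-(3-chloro-2-hydroxy-4,6-dimethoxyphenyl)ethan-1-one | COc1cc(OC)c(C(C)=O)c(O)c1Cl
F3 | step 7 | (E)-1-(3-chloro-2-hydroxy-4,6-dimethoxyphenyl)-3-(dimethylamino)prop-2-en-1-one | COc1cc(OC)c(C(=O)/C=C/N(C)C)c(O)c1Cl
F4 | step 7 | 8-chloro-3-iodo-5,7-dimethoxy-4H-chromen-4-one | COc1cc(OC)c2c(=O)c(I)coc2c1Cl
F5 | step 7 | 7-methoxy-3-(4-methoxyphenyl)-8-[4-(4,4,5,5-tetramethyl-1,3,2-dioxaborolan-2-yl)phenoxy]-4H-chromen-4-one | COc1ccc(-c2coc3c(Oc4ccc(B5OC(C)(C)C(C)(C)O5)cc4)c(OC)ccc3c2=O)cc1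
F6 | step 1 | 3,5-dimethoxyphenyl N,N-diethylcarbamate | CCN(CC)C(=O)Oc1cc(OC)cc(OC)c1
F7 | step 1 | 2-chloro-3,5-dimethoxyphenyl N,N-diethylcarbamate | CCN(CC)C(=O)Oc1cc(OC)cc(OC)c1Cl
F8 | step 5 | 4-{[7-methoxy-3-(4-methoxyphenyl)-4-oxo-4H-chromen-8-yl]oxy}benzaldehyde | COc1ccc(-c2coc3c(Oc4ccc(C=O)cc4)c(OC)ccc3c2=O)cc1
F9 | step 5 | 8-(4-ethynylphenoxy)-7-methoxy-3-(4-methoxyphenyl)-4H-chromen-4-one | COc1ccc(-c2coc3c(Oc4ccc(C#C)cc4)c(OC)ccc3c2=O)cc1
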